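**Retrosynthetic overview**

1. Target 24 comes from tetramethyl ether 23 (BBr3). 23 comes from seco bromophenol 22 by an Ullmann C–O macrocyclisation (ring B phenol oxygen to the ring A C–Br carbon), which closes the 17-membered macrocycle last.
2. 22 comes from phosphonium salt 17 and 3-bromo-4,5-dimethoxybenzaldehyde 18 (Wittig, diimide), which sets the ring D–CH2CH2–ring A bridge. 17 comes from benzoate 15.
3. 15 comes from aryl ethynyl ether 12 and pyrone 13 by Diels–Alder addition with loss of CO2. The feature used: the ether oxygen between rings C and D sits on a ring C carbon flanked by C–OH and by the carbon bearing the CH2CH2 chain, and ring D is an ortho-phenylene with four contiguous CH groups. Ring D is therefore assembled from the two ethynyl carbons already on that oxygen plus pyrone C3–C6, and the pyrone ester carbon becomes the benzylic CH2 toward ring A.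
4. 12 comes from phenol 6 and trichloroethylene 7. 6 comes from ring C aldehyde 3 and ring B phosphonium salt 2 (Wittig, diimide).
5. Ring order: rings A, B and C are bought, ring D is built in step 6, the macrocycle is closed in step 12.

Key step: step 6

Assumption: the target has no stereocentre and is treated as conformationally mobile, so no stereocontrol is planned; both stilbenes are carried as E/Z mixtures because each is saturated in the following step.

**Route**

Step 1
Reactants: 1 4-(benzyloxy)benzyl chloride
Product: 2 [4-(benzyloxy)benzyl]triphenylphosphonium chloride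
Conditions: PPh3, toluene, reflux
Reagents that add atoms: triphenylphosphine, c1ccc(cc1)P(c1ccccc1)c1ccccc1
Why: SN2 quaternisation of triphenylphosphine by a benzylic chloride, with the salt expected to precipitate from hot toluene.

Step 2
Reactants: 2 [4-(benzyloxy)benzyl]triphenylphosphonium chloride; 3 2-hydroxy-3,4-dimethoxybenzaldehyde
Product: 5 6-[2-[4-(benzyloxy)phenyl]ethenyl]-2,3-dimethoxyphenol (E/Z mixture), via phosphonium ylide 4 (not isolated)
Conditions: KOtBu (2.5 equiv), THF, 0 °C → rt; aq NH4Cl
Reagents that add atoms: none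
Why: Wittig olefination in which the semistabilised benzylic ylide 4 should still add to the aldehyde although the excess base holds the ortho phenol deprotonated, and the alkene geometry is irrelevant because the double bond is reduced next.

Step 3
Reactants: 5 6-[2-[4-(benzyloxy)phenyl]ethenyl]-2,3-dimethoxyphenol (E/Z mixture)
Product: 6 6-[2-[4-(benzyloxy)phenyl]ethyl]-2,3-dimethoxyphenol
Conditions: TsNHNH2 (excess), NaOAc, DME/H2O, reflux
Reagents that add atoms: none
Why: Diimide reduction, in which diimide released from the sulfonyl hydrazide transfers two hydrogens to the stilbene in a concerted syn fashion and cannot hydrogenolyse the benzyl ether.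

Step 4
Reactants: 6 6-[2-[4-(benzyloxy)phenyl]ethyl]-2,3-dimethoxyphenol; 7 trichloroethylene
Product: 9 1-[2-[4-(benzyloxy)phenyl]ethyl]-2-[(E)-1,2-dichloroethenyloxy]-3,4-dimethoxybenzene, via dichloroacetylene 8 (not isolated)
Conditions: K2CO3, DMF, 70 °C
Reagents that add atoms: none
Why: Base-mediated phenol addition to trichloroethylene, in which K2CO3 eliminates HCl from 7 to give 8 and the phenoxide adds anti to this small linear electrophile, which the doubly flanked oxygen can reach, to give the (E)-1,2-dichlorovinyl ether.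

Step 5
Reactants: 9 1-[2-[4-(benzyloxy)phenyl]ethyl]-2-[(E)-1,2-dichloroethenyloxy]-3,4-dimethoxybenzene
Product: 12 1-[2-[4-(benzyloxy)phenyl]ethyl]-2-(ethynyloxy)-3,4-dimethoxybenzene, via chloroethynyl ether 10 (not isolated), via lithium acetylide 11 (not isolated)
Conditions: n-BuLi (3 equiv), Et2O, −78 → −40 °C; then H2O, −78 °C; used promptly
Reagents that add atoms: none
Why: Dehydrochlorination followed by lithium–chlorine exchange, in which n-BuLi removes the vinylic proton, LiCl is lost to give 10, a second equivalent converts 10 into 11, and protonation gives the terminal aryl ethynyl ether, while the benzyl and methyl ethers should not be metalated at this temperature.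

Step 6
Reactants: 12 1-[2-[4-(benzyloxy)phenyl]ethyl]-2-(ethynyloxy)-3,4-dimethoxybenzene; 13 methyl 2-oxo-2H-pyran-3-carboxylate
Product: 15 methyl 2-[6-[2-[4-(benzyloxy)phenyl]ethyl]-2,3-dimethoxyphenoxy]benzoate, via bicyclic lactone 14 (not isolated)
Conditions: 13 (3 equiv), toluene, 110 °C, sealed tube, Ar
Reagents that add atoms: none
Why: The ester at pyrone C3 lowers the diene LUMO, so 13 should engage the oxygen-substituted alkyne of 12 in an inverse-electron-demand [4+2] cycloaddition across C3 and C6 to give bridged lactone 14, which expels CO2 by retro-[4+2] at the reaction temperature and delivers ring D directly as a benzene ring. The closest known reaction type is the CO2-extruding benzannulation of 3-carbomethoxy-2-pyrone with ketene acetals and ynamines to 2-donor-substituted benzoates; the aryloxyalkyne belongs to the same donor-substituted class but is less electron-rich, which is why heat and an excess of 13 are planned. Ring D is closed by an intermolecular cycloaddition that forms two C–C bonds (oxygen-bearing alkyne carbon to C3, terminal alkyne carbon to C6) followed by cycloreversion. The two bridgehead centres of 14 disappear on aromatisation, so the product has no stereocentre to control. The step needs one regiochemistry, aryloxy ortho to the ester, and the polarisation of both partners should secure it: the oxygen lone pair makes the terminal CH carbon the nucleophilic end, and C6 is the electrophilic terminus of the ester-activated diene, as in the ketene acetal series. An aryl ethynyl ether has no hydrogen on the carbon attached to oxygen and so cannot fragment to a ketene by the retro-ene path that limits alkyl ynol ethers on heating, and the benzyl ether, methyl ethers and arene rings are inert to 13.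

Step 7
Reactants: 15 methyl 2-[6-[2-[4-(benzyloxy)phenyl]ethyl]-2,3-dimethoxyphenoxy]benzoate
Product: 16 [2-[6-[2-[4-(benzyloxy)phenyl]ethyl]-2,3-dimethoxyphenoxy]phenyl]methanol
Conditions: LiAlH4, THF, 0 °C; then H2O
Reagents that add atoms: none
Why: Hydride reduction of the aryl ester to the benzylic alcohol, with all ether functions inert to LiAlH4.

Step 8
Reactants: 16 [2-[6-[2-[4-(benzyloxy)phenyl]ethyl]-2,3-dimethoxyphenoxy]phenyl]methanol
Product: 17 [2-[6-[2-[4-(benzyloxy)phenyl]ethyl]-2,3-dimethoxyphenoxy]benzyl]triphenylphosphonium bromide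
Conditions: PPh3·HBr, MeCN, reflux
Reagents that add atoms: triphenylphosphine hydrobromide, [Br-].c1ccc(cc1)[PH+](c1ccccc1)c1ccccc1
Why: One-flask acid-promoted substitution of a benzylic hydroxyl by triphenylphosphine, a standard way to make benzylphosphonium salts directly from benzylic alcohols, under which aryl ethers should persist.

Step 9
Reactants: 17 [2-[6-[2-[4-(benzyloxy)phenyl]ethyl]-2,3-dimethoxyphenoxy]benzyl]triphenylphosphonium bromide; 18 3-bromo-4,5-dimethoxybenzaldehyde
Product: 20 1-[2-[4-(benzyloxy)phenyl]ethyl]-2-[2-[2-(3-bromo-4,5-dimethoxyphenyl)ethenyl]phenoxy]-3,4-dimethoxybenzene (E/Z mixture), via phosphonium ylide 19 (not isolated)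
Conditions: K2CO3, 18-crown-6 (cat.), CH2Cl2, reflux
Reagents that add atoms: none
Why: Wittig olefination under solid–liquid phase-transfer conditions, in which ylide 19 condenses with the aromatic aldehyde while the aryl bromide and the ethers are spectators.

Step 10
Reactants: 20 1-[2-[4-(benzyloxy)phenyl]ethyl]-2-[2-[2-(3-bromo-4,5-dimethoxyphenyl)ethenyl]phenoxy]-3,4-dimethoxybenzene (E/Z mixture)
Product: 21 1-[2-[4-(benzyloxy)phenyl]ethyl]-2-[2-[2-(3-bromo-4,5-dimethoxyphenyl)ethyl]phenoxy]-3,4-dimethoxybenzene
Conditions: TsNHNH2 (excess), NaOAc, DME/H2O, reflux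
Reagents that add atoms: none
Why: Diimide reduction saturates the stilbene while sparing the aryl bromide and the benzyl ether, both of which would be at risk under catalytic hydrogenation.

Step 11
Reactants: 21 1-[2-[4-(benzyloxy)phenyl]ethyl]-2-[2-[2-(3-bromo-4,5-dimethoxyphenyl)ethyl]phenoxy]-3,4-dimethoxybenzene
Product: 22 4-[2-[2-[2-[2-(3-bromo-4,5-dimethoxyphenyl)ethyl]phenoxy]-3,4-dimethoxyphenyl]ethyl]phenol
Conditions: BCl3, pentamethylbenzene, CH2Cl2, −78 °C; then MeOH/H2O
Reagents that add atoms: none
Why: Lewis-acid debenzylation in which BCl3 ionises the benzyl aryl ether at low temperature and pentamethylbenzene captures the benzyl cation by Friedel–Crafts alkylation, so that the electron-rich rings are not benzylated and the methyl ethers and the bromide should stay intact.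

Step 12
Reactants: 22 4-[2-[2-[2-[2-(3-bromo-4,5-dimethoxyphenyl)ethyl]phenoxy]-3,4-dimethoxyphenyl]ethyl]phenol
Product: 23 macrocyclic tetramethyl ether (tetra-O-methyl derivative of the target)
Conditions: CuI (cat.), N,N-dimethylglycine hydrochloride, Cs2CO3, 1,4-dioxane, 100 °C, 2 mM, slow addition of 22
Reagents that add atoms: none
Why: Intramolecular Ullmann diaryl ether synthesis under high dilution joins the ring B phenol oxygen to the ring A carbon bearing bromine and closes the 17-membered macrocycle, a copper-catalysed C–O coupling that is established for macrocyclic diaryl ethers with ortho-methoxy aryl bromides.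

Step 13
Reactants: 23 macrocyclic tetramethyl ether
Product: 24 target compound CNP0114693.0
Conditions: BBr3 (excess), CH2Cl2, −78 °C → rt; then H2O, under Ar
Reagents that add atoms: none
Why: BBr3 demethylation cleaves the four aryl methyl ethers by Lewis-acid complexation and bromide attack at methyl, while the two diaryl ether bonds are not cleaved under these conditions.

**Compound list**

1 | 4-(benzyloxy)benzyl chloride | ClCc1ccc(OCc2ccccc2)cc1 | starting material
2 | [4-(benzyloxy)benzyl]triphenylphosphonium chloride | [Cl-].c1ccc(cc1)[P+](Cc1ccc(OCc2ccccc2)cc1)(c1ccccc1)c1ccccc1 | intermediate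
3 | 2-hydroxy-3,4-dimethoxybenzaldehyde | COc1ccc(C=O)c(O)c1OC | starting material
4 | [4-(benzyloxy)benzylidene]triphenylphosphorane (ylide of 2) | [CH-](c1ccc(OCc2ccccc2)cc1)[P+](c1ccccc1)(c1ccccc1)c1ccccc1 | intermediate (not isolated)
5 | 6-[2-[4-(benzyloxy)phenyl]ethenyl]-2,3-dimethoxyphenol, E/Z mixture (alkene geometry not controlled) | COc1ccc(C=Cc2ccc(OCc3ccccc3)cc2)c(O)c1OC | intermediate
6 | 6-[2-[4-(benzyloxy)phenyl]ethyl]-2,3-dimethoxyphenol | COc1ccc(CCc2ccc(OCc3ccccc3)cc2)c(O)c1OC | intermediate
7 | trichloroethylene | ClC=C(Cl)Cl | starting material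
8 | dichloroacetylene | ClC#CCl | intermediate (not isolated)
9 | 1-[2-[4-(benzyloxy)phenyl]ethyl]-2-[(E)-1,2-dichloroethenyloxy]-3,4-dimethoxybenzene | COc1ccc(CCc2ccc(OCc3ccccc3)cc2)c(O/C(Cl)=C\Cl)c1OC | intermediate
10 | 1-[2-[4-(benzyloxy)phenyl]ethyl]-2-(chloroethynyloxy)-3,4-dimethoxybenzene | COc1ccc(CCc2ccc(OCc3ccccc3)cc2)c(OC#CCl)c1OC | intermediate (not isolated)
11 | lithium acetylide of 12 | [Li]C#COc1c(CCc2ccc(OCc3ccccc3)cc2)ccc(OC)c1OC | intermediate (not isolated)
12 | 1-[2-[4-(benzyloxy)phenyl]ethyl]-2-(ethynyloxy)-3,4-dimethoxybenzene | C#COc1c(CCc2ccc(OCc3ccccc3)cc2)ccc(OC)c1OC | intermediate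
13 | methyl 2-oxo-2H-pyran-3-carboxylate | COC(=O)C1=CC=COC1=O | starting material
14 | methyl 5-aryloxy-3-oxo-2-oxabicyclo[2.2.2]octa-5,7-diene-4-carboxylate, aryl = ring C unit of 12 (racemic, one enantiomer drawn) | COC(=O)[C@@]12C=C[C@@H](OC1=O)C=C2Oc1c(CCc2ccc(OCc3ccccc3)cc2)ccc(OC)c1OC | intermediate (not isolated)
15 | methyl 2-[6-[2-[4-(benzyloxy)phenyl]ethyl]-2,3-dimethoxyphenoxy]benzoate | COC(=O)c1ccccc1Oc1c(CCc2ccc(OCc3ccccc3)cc2)ccc(OC)c1OC | intermediate
16 | [2-[6-[2-[4-(benzyloxy)phenyl]ethyl]-2,3-dimethoxyphenoxy]phenyl]methanol | OCc1ccccc1Oc1c(CCc2ccc(OCc3ccccc3)cc2)ccc(OC)c1OC | intermediate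
17 | [2-[6-[2-[4-(benzyloxy)phenyl]ethyl]-2,3-dimethoxyphenoxy]benzyl]triphenylphosphonium bromide | [Br-].c1ccc(cc1)[P+](Cc1ccccc1Oc1c(CCc2ccc(OCc3ccccc3)cc2)ccc(OC)c1OC)(c1ccccc1)c1ccccc1 | intermediate
18 | 3-bromo-4,5-dimethoxybenzaldehyde | COc1cc(C=O)cc(Br)c1OC | starting material
19 | ylide of 17 | c1ccc(cc1)[P+]([CH-]c1ccccc1Oc1c(CCc2ccc(OCc3ccccc3)cc2)ccc(OC)c1OC)(c1ccccc1)c1ccccc1 | intermediate (not isolated)
20 | 1-[2-[4-(benzyloxy)phenyl]ethyl]-2-[2-[2-(3-bromo-4,5-dimethoxyphenyl)ethenyl]phenoxy]-3,4-dimethoxybenzene, E/Z mixture (alkene geometry not controlled) | COc1cc(C=Cc2ccccc2Oc2c(CCc3ccc(OCc4ccccc4)cc3)ccc(OC)c2OC)cc(Br)c1OC | intermediate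
21 | 1-[2-[4-(benzyloxy)phenyl]ethyl]-2-[2-[2-(3-bromo-4,5-dimethoxyphenyl)ethyl]phenoxy]-3,4-dimethoxybenzene | COc1cc(CCc2ccccc2Oc2c(CCc3ccc(OCc4ccccc4)cc3)ccc(OC)c2OC)cc(Br)c1OC | intermediate
22 | 4-[2-[2-[2-[2-(3-bromo-4,5-dimethoxyphenyl)ethyl]phenoxy]-3,4-dimethoxyphenyl]ethyl]phenol | COc1cc(CCc2ccccc2Oc2c(CCc3ccc(O)cc3)ccc(OC)c2OC)cc(Br)c1OC | intermediate
23 | macrocyclic tetramethyl ether (tetra-O-methyl derivative of the target) | COc1cc2cc(c1OC)Oc1ccc(cc1)CCc1ccc(OC)c(OC)c1Oc1ccccc1CC2 | intermediate
24 | CNP0114693.0, the macrocyclic bis(bibenzyl) tetraphenol (achiral) | Oc1cc2cc(c1O)Oc1ccc(cc1)CCc1ccc(O)c(O)c1Oc1ccccc1CC2 | target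

**Step count and risk**

Total step count: 13. Longest linear sequence: 13 steps (from 1 to 24; compounds 3, 7, 13 and 18 are bought and enter this single line).

Steps most likely to fail:

Step 6. The aryloxyalkyne may polymerise or hydrate faster than it adds to the pyrone, because it is a weaker donor than the ketene acetals and ynamines for which this benzannulation is established; regioselectivity could also erode if bond formation becomes more synchronous. Fallback: the conventional alternative sets out from phenol 6 and gives up the pyrone construction. Nucleophilic aromatic substitution of 2-fluorobenzaldehyde by the phenoxide of 6 (K2CO3, DMA, 140 °C) would give 2-[6-[2-[4-(benzyloxy)phenyl]ethyl]-2,3-dimethoxyphenoxy]benzaldehyde F1. Reduction with NaBH4 (MeOH/THF, 0 °C) brings the material back to the route at alcohol 16.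

Step 12. Intermolecular coupling and oligomerisation may outrun ring closure, and oxidative addition at the electron-rich, ortho-substituted bromide may be slow enough for protodebromination to compete. Fallback: the ring is closed at the ring D–ring A ethylene bridge instead, setting out from ester 15.
- Hydrogenolysis (H2, Pd/C, EtOAc) would give methyl 2-[6-[2-(4-hydroxyphenyl)ethyl]-2,3-dimethoxyphenoxy]benzoate F2.
- Aldehyde 18 is protected with ethylene glycol (TsOH, toluene, azeotropic removal of water) as 2-(3-bromo-4,5-dimethoxyphenyl)-1,3-dioxolane F3.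
- Intermolecular Ullmann coupling of F2 with F3 (CuI, N,N-dimethylglycine hydrochloride, Cs2CO3, dioxane, 100 °C) would give the diaryl ether ester acetal F4.
- LiAlH4 reduction gives the benzylic alcohol acetal F5.
- PPh3·HBr in refluxing MeCN with aqueous work-up forms the phosphonium salt and frees the aldehyde, giving the phosphonium bromide aldehyde F6.
- NaOMe in CH2Cl2 under high dilution generates the ylide F7, which closes by intramolecular Wittig reaction to the macrocyclic stilbene F8.
- Hydrogenation (H2, Pd/C, EtOAc) returns to the route at 23.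

Step 5. The terminal aryl ethynyl ether may be lost by polymerisation or hydration during isolation and storage, and competing benzylic deprotonation of the benzyl ether by n-BuLi would lower the mass balance. Fallback: setting out from 9, the same n-BuLi treatment is used but lithium acetylide 11 is quenched with Me3SiCl. This would give the storable silyl-capped ynol ether [2-[6-[2-[4-(benzyloxy)phenyl]ethyl]-2,3-dimethoxyphenoxy]ethynyl]trimethylsilane F9. The silyl group is removed with Bu4NF (THF, −20 °C) immediately before the cycloaddition, which rejoins the route at 12.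

**Further compounds**

F1 | step 6 | 2-[6-[2-[4-(benzyloxy)phenyl]ethyl]-2,3-dimethoxyphenoxy]benzaldehyde | O=Cc1ccccc1Oc1c(CCc2ccc(OCc3ccccc3)cc2)ccc(OC)c1OC
F2 | step 12 | methyl 2-[6-[2-(4-hydroxyphenyl)ethyl]-2,3-dimethoxyphenoxy]benzoate | COC(=O)c1ccccc1Oc1c(CCc2ccc(O)cc2)ccc(OC)c1OC
F3 | step 12 | 2-(3-bromo-4,5-dimethoxyphenyl)-1,3-dioxolane | COc1cc(C2OCCO2)cc(Br)c1OC
F4 | step 12 | methyl 2-[6-[2-[4-[5-(1,3-dioxolan-2-yl)-2,3-dimethoxyphenoxy]phenyl]ethyl]-2,3-dimethoxyphenoxy]benzoate | COC(=O)c1ccccc1Oc1c(CCc2ccc(Oc3cc(C4OCCO4)cc(OC)c3OC)cc2)ccc(OC)c1OC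
F5 | step 12 | [2-[6-[2-[4-[5-(1,3-dioxolan-2-yl)-2,3-dimethoxyphenoxy]phenyl]ethyl]-2,3-dimethoxyphenoxy]phenyl]methanol | OCc1ccccc1Oc1c(CCc2ccc(Oc3cc(C4OCCO4)cc(OC)c3OC)cc2)ccc(OC)c1OC
F6 | step 12 | [2-[6-[2-[4-(5-formyl-2,3-dimethoxyphenoxy)phenyl]ethyl]-2,3-dimethoxyphenoxy]benzyl]triphenylphosphonium bromide | [Br-].O=Cc1cc(OC)c(OC)c(Oc2ccc(CCc3ccc(OC)c(OC)c3Oc3ccccc3C[P+](c3ccccc3)(c3ccccc3)c3ccccc3)cc2)c1
F7 | step 12 | ylide of F6 | O=Cc1cc(OC)c(OC)c(Oc2ccc(CCc3ccc(OC)c(OC)c3Oc3ccccc3[CH-][P+](c3ccccc3)(c3ccccc3)c3ccccc3)cc2)c1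
F8 | step 12 | macrocyclic stilbene tetramethyl ether, E/Z mixture | COc1cc2cc(c1OC)Oc1ccc(cc1)CCc1ccc(OC)c(OC)c1Oc1ccccc1C=C2
F9 | step 5 | [2-[6-[2-[4-(benzyloxy)phenyl]ethyl]-2,3-dimethoxyphenoxy]ethynyl]trimethylsilane | C[Si](C)(C)C#COc1c(CCc2ccc(OCc3ccccc3)cc2)ccc(OC)c1OC
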